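**Plan**

- Hardest features: the trans C3/C4 pair of lactone ring B lies next to a trisubstituted alkene (Cα on C4, Cβ = CH) whose CO2H is cis to C4. The three side-chain carboxyls must end as Me/Me/H. Ring A must be joined at C4a, its least nucleophilic carbon.
- Enabling feature: C3, C4, Cα, Cβ and the carboxyl carbons on C3 and on Cβ make a six-carbon chain. Bonding those two carboxyl carbons to each other gives the ring of a 3,4-dioxygenated benzoate, with the Cα ester as its CO2Me. The cis relation of C4 and CO2H across Cα=Cβ is the trace of that ring.
- Cuts: ring B at C4–C4a and C1–O2 gives a 2,4,5-trioxygenated benzoic acid and a cis-epoxide. Removing the oxirane oxygen gives a Z-alkene. Rejoining the two carboxyl carbons gives an ether of methyl isovanillate.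
- Forward order: the benzoate ring is opened first, then the oxirane is made, and ring B is closed last (C4–C4a, then O2–C1). Ring A is bought.
- Stereochemistry: both alkene geometries are inherited from the benzene ring. A catalyst-controlled epoxidation sets two centres. SN2 inversion at C4 turns the cis-epoxide into the trans-lactone, and C3 keeps its C–O bond.

Key step: step 2

Remark: the SMILES is read as the (3S,4R)-trans-lactone with an (E)-alkene (C4 cis to CO2H). In step 3 whichever catalyst enantiomer delivers the drawn epoxide is taken, and both ligand antipodes are available.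

**Step 1**
Reactants: 1 methyl 3-hydroxy-4-methoxybenzoate (methyl isovanillate); 2 isobutene
Product: 3 methyl 3-(tert-butoxy)-4-methoxybenzoate
Conditions: isobutene (excess), TfOH (5 mol %), CH2Cl2, −78 → −20 °C
Reagents that add atoms: isobutene (2), CC(C)=C
Why: Acid-catalysed addition of the phenol O–H to isobutene is the standard aryl tert-butyl ether synthesis; it should work at low temperature because the ester-deactivated ring resists C-tert-butylation, and it places on O3 the alkyl group that will become the acid-labile ester of the future free acid.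

**Step 2**
Reactants: 3 methyl 3-(tert-butoxy)-4-methoxybenzoate
Product: 5 1-tert-butyl 6-methyl (2E,4Z)-3-(methoxycarbonyl)hexa-2,4-dienedioate, via primary ozonide 4 (not isolated)
Conditions: O3 (1.0 equiv, titrated CH2Cl2 solution), CH2Cl2, −78 °C, dark; then Me2S, −78 → 0 °C
Reagents that add atoms: ozone, [O-][O+]=O
Why: Ozone adds as a 1,3-dipole across C3–C4 of 3, the only ring bond whose two carbons both carry an oxygen donor, to give primary ozonide 4; its cycloreversion breaks C3–C4 and Me2S takes up the third oxygen, so each ArC–OR carbon ends as the ester carbon RO–C=O. The closest known reaction type is the ozonolytic opening of 1,2-dialkoxybenzene (veratrole-type) rings to cis,cis-muconic diesters, and the step copies the presumed biogenesis of this side chain, in which a galloyl ring is cut between two oxygenated carbons. No ring is closed and no stereocentre is formed; the cis geometry of the ring is passed on, so arene C1=C2 becomes the (2E) bond with the future C4 cis to the future CO2H, and arene C5=C6 becomes the (4Z) bond that the cis-epoxide needs. The three carboxyl groups are differentiated in the same operation: the O-tert-butyl carbon becomes the acid-labile ester of the future free acid, while the O-methyl carbon and the old CO2Me become the two methyl esters of the target. The step needs site selectivity among the ring bonds and a stop after one equivalent of ozone; the first is secured by the two donors on C3/C4 against the ester-deactivated C1, C2 and C6, the second by the one or two ester groups on each C=C of 5, the limiting charge of ozone and the low temperature. Me2S is used instead of a phosphine because phosphines add to Z-enoates and would isomerise them.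

**Step 3**
Reactants: 5 1-tert-butyl 6-methyl (2E,4Z)-3-(methoxycarbonyl)hexa-2,4-dienedioate
Product: 6 methyl (2S,3S)-3-[(E)-4-(tert-butoxy)-1-methoxy-1,4-dioxobut-2-en-2-yl]oxirane-2-carboxylate
Conditions: [Mn(OTf)2(Me2N-PDP)] (1 mol %; the antipode that gives the (2S,3S)-epoxide), 30 % aq H2O2 (1.5 equiv, slow addition), 2-ethylhexanoic acid (2 equiv), MeCN, −30 °C
Reagents that add atoms: hydrogen peroxide, OO
Why: In this enantioselective epoxidation of an electron-poor Z-olefin (aminopyridine–manganese catalyst, H2O2, carboxylic acid co-ligand; oxygen transfer that keeps the olefin geometry), the 1,2-disubstituted C4=C5 bond with one ester should react before the trisubstituted C2=C3 bond with two, the cis geometry is retained, and the chiral catalyst selects the face, which sets both (2S,3S) centres.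

**Step 4**
Reactants: 7 2,4,5-trihydroxybenzaldehyde; 8 benzyl bromide
Product: 9 2,4,5-tris(benzyloxy)benzaldehyde
Conditions: BnBr (3.5 equiv), K2CO3 (4 equiv), DMF, 60 °C, under N2
Reagents that add atoms: benzyl bromide (8), BrCc1ccccc1
Why: A threefold Williamson ether synthesis on the phenoxides masks the oxidation-prone hydroxyquinol ring with groups that survive Pd(II) in hot HFIP and can later be removed without hydrogen.

**Step 5**
Reactants: 9 2,4,5-tris(benzyloxy)benzaldehyde
Product: 10 2,4,5-tris(benzyloxy)benzoic acid
Conditions: NaClO2, NaH2PO4, 2-methylbut-2-ene (excess), t-BuOH/THF/H2O, 0 °C → rt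
Reagents that add atoms: sodium chlorite, [Na+].[O-]Cl=O
Why: The Pinnick oxidation converts the aldehyde into the acid under buffered conditions, and the alkene scavenger removes HOCl before it can chlorinate the electron-rich ring.

**Step 6**
Reactants: 6 methyl (2S,3S)-3-[(E)-4-(tert-butoxy)-1-methoxy-1,4-dioxobut-2-en-2-yl]oxirane-2-carboxylate; 10 2,4,5-tris(benzyloxy)benzoic acid
Product: 12 methyl (3S,4R)-5,6,8-tris(benzyloxy)-4-[(E)-4-(tert-butoxy)-1-methoxy-1,4-dioxobut-2-en-2-yl]-1-oxo-3,4-dihydro-1H-isochromene-3-carboxylate, via hydroxy acid 11 (not isolated)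
Conditions: Pd(OAc)2 (10 mol %), N-acetyl-tert-leucine (20 mol %), KOAc (1 equiv), HFIP, 75 °C
Reagents that add atoms: none
Why: In this carboxylate-directed Pd(II) C–H alkylation with an epoxide followed by lactonisation (a reaction type known for benzoic acids with terminal and internal epoxides), the potassium carboxylate steers metalation to C6–H, the only C–H ortho to it, the aryl–Pd bond opens the K+/HFIP-activated oxirane by SN2 attack at the allylic carbon remote from the ester with inversion (giving 4R) while the C–O bond at the ester-bearing carbon is untouched (3S), and hydroxy acid 11 closes ring B by 6-exo-trig lactonisation, so the cis-epoxide becomes the trans-lactone, with the bulky tert-butyl ester and allylic strain holding back closure onto the side-chain esters.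

**Step 7**
Reactants: 12 methyl (3S,4R)-5,6,8-tris(benzyloxy)-4-[(E)-4-(tert-butoxy)-1-methoxy-1,4-dioxobut-2-en-2-yl]-1-oxo-3,4-dihydro-1H-isochromene-3-carboxylate
Product: 13 (E)-3-[(3S,4R)-5,6,8-trihydroxy-3-(methoxycarbonyl)-1-oxo-3,4-dihydro-1H-isochromen-4-yl]-4-methoxy-4-oxobut-2-enoic acid (target)
Conditions: BCl3 (10 equiv), pentamethylbenzene (15 equiv), CH2Cl2, −78 → 0 °C; aqueous work-up under Ar
Reagents that add atoms: none
Why: Lewis-acid dealkylation with BCl3 and a non-basic cation trap should cleave the three aryl benzyl ethers and the tert-butyl ester in one operation, without hydrogen (the alkene survives) and without base (C3–H, C4–H and the lactone are not disturbed), and the methyl esters are inert at this temperature.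

**Compound list**

1 | methyl 3-hydroxy-4-methoxybenzoate (methyl isovanillate) | COC(=O)c1ccc(OC)c(O)c1 | starting material
2 | isobutene | CC(C)=C | starting material
3 | methyl 3-(tert-butoxy)-4-methoxybenzoate | COC(=O)c1ccc(OC)c(OC(C)(C)C)c1 | intermediate
4 | primary ozonide of 3 (1,2,3-trioxolane fused across C3–C4, cis-fused, racemic) | COC(=O)C1=CC2(OC(C)(C)C)OOOC2(OC)C=C1 | intermediate
5 | 1-tert-butyl 6-methyl (2E,4Z)-3-(methoxycarbonyl)hexa-2,4-dienedioate | COC(=O)/C=C\C(C(=O)OC)=C/C(=O)OC(C)(C)C | intermediate
6 | methyl (2S,3S)-3-[(E)-4-(tert-butoxy)-1-methoxy-1,4-dioxobut-2-en-2-yl]oxirane-2-carboxylate | COC(=O)[C@H]1O[C@H]1/C(C(=O)OC)=C\C(=O)OC(C)(C)C | intermediate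
7 | 2,4,5-trihydroxybenzaldehyde | O=Cc1cc(O)c(O)cc1O | starting material
8 | benzyl bromide | BrCc1ccccc1 | starting material
9 | 2,4,5-tris(benzyloxy)benzaldehyde | O=Cc1cc(OCc2ccccc2)c(OCc2ccccc2)cc1OCc1ccccc1 | intermediate
10 | 2,4,5-tris(benzyloxy)benzoic acid | OC(=O)c1cc(OCc2ccccc2)c(OCc2ccccc2)cc1OCc1ccccc1 | intermediate
11 | 3,4,6-tris(benzyloxy)-2-[(1R,2S)-ring-opened hydroxy triester side chain]benzoic acid (hydroxy acid) | COC(=O)/C(=C/C(=O)OC(C)(C)C)[C@@H](c1c(OCc2ccccc2)c(OCc2ccccc2)cc(OCc2ccccc2)c1C(=O)O)[C@H](O)C(=O)OC | intermediate
12 | methyl (3S,4R)-5,6,8-tris(benzyloxy)-4-[(E)-4-(tert-butoxy)-1-methoxy-1,4-dioxobut-2-en-2-yl]-1-oxo-3,4-dihydro-1H-isochromene-3-carboxylate | COC(=O)/C(=C/C(=O)OC(C)(C)C)[C@H]1c2c(OCc3ccccc3)c(OCc3ccccc3)cc(OCc3ccccc3)c2C(=O)O[C@@H]1C(=O)OC | intermediate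
13 | (E)-3-[(3S,4R)-5,6,8-trihydroxy-3-(methoxycarbonyl)-1-oxo-3,4-dihydro-1H-isochromen-4-yl]-4-methoxy-4-oxobut-2-enoic acid | COC(=O)/C(=C/C(=O)O)[C@H]1c2c(O)c(O)cc(O)c2C(=O)O[C@@H]1C(=O)OC | target

**Step count**

Total step count: 7.
Longest linear sequence: 5 (steps 1, 2, 3, 6, 7).

**Steps most likely to fail**

**Step 2.** Ozone may go on to attack the newly formed diene. It may also add to a neighbouring ring bond, because the twisted tert-butoxy group is a weaker donor than methoxy. The Z-enoate may isomerise during work-up.

The fallback sets out from isobutene 2 and comes back at diene 5; it assembles the chain by cross-coupling instead of ring opening. Isobutene 2 is added to acetic acid (H2SO4 cat.) to give tert-butyl acetate F1. Its lithium enolate (LDA, THF, −78 °C) is acylated with dimethyl oxalate in a crossed Claisen condensation to give 4-tert-butyl 1-methyl 2-oxobutanedioate F2. The chelated sodium enolate (NaH, then Tf2O, −78 °C) gives 4-tert-butyl 1-methyl (Z)-2-(trifluoromethylsulfonyloxy)but-2-enedioate F3, in which the triflate is cis to CO2tBu. A Stille coupling with methyl (Z)-3-(tributylstannyl)acrylate (Pd(PPh3)4, CuI cat., DMF, rt) joins the two sp2 carbons with retention on both sides and gives 5.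

**Step 6.** Several things may go wrong:
- The oxirane may be opened at the wrong site, either at the ester-bearing carbon or in the SN2′ sense.
- The aryl–palladium species may insert into the fumarate-type double bond.
- The carboxylate may O-alkylate.
- The neighbouring tert-butyl ester may take part in opening the epoxide in hot HFIP.
- The freed hydroxyl may close onto a side-chain ester.

The fallback sets out from acid 10 and comes back at lactone 12; it replaces catalytic C–H activation by a preformed aryl–metal reagent at low temperature. Acid 10 is methylated (MeI, K2CO3, DMF) to methyl 2,4,5-tris(benzyloxy)benzoate F4. Ester-directed ortho-magnesiation (TMPMgCl·LiCl, THF, −20 °C) at the position between CO2Me and OBn gives the arylmagnesium chloride F5. This is transmetalated with Et2AlCl to the arylaluminium species, the class of reagent that substitutes γ,δ-epoxy enoates at the γ-carbon with inversion, and is combined with epoxide 6 at −78 → −20 °C to give the hydroxy tetraester F6. F6 is closed to 12 with a catalytic amount of TsOH in toluene.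

**Step 3.** Turnover may be slow on a doubly deactivated olefin, facial selectivity may be poor, and the cis geometry may be partly lost.

The fallback sets out from diene 5 and comes back at epoxide 6; it replaces asymmetric catalysis by a stereospecific racemic epoxidation followed by enzymatic resolution. Methyl(trifluoromethyl)dioxirane generated in situ (Oxone, CF3COCH3, NaHCO3, MeCN/H2O, 0 °C) transfers oxygen in a concerted way and gives the racemic cis-epoxide F7. A lipase, screened for hydrolysis of the oxirane-2-carboxylate methyl ester of the (2R,3R)-enantiomer (toluene/pH 7 buffer), converts that enantiomer into the (2R,3R)-epoxy acid F8. F8 is removed by a bicarbonate wash, leaving 6.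

**Further compounds**

F1 | step 2 | tert-butyl acetate | CC(=O)OC(C)(C)C
F2 | step 2 | 4-tert-butyl 1-methyl 2-oxobutanedioate | COC(=O)C(=O)CC(=O)OC(C)(C)C
F3 | step 2 | 4-tert-butyl 1-methyl (Z)-2-(trifluoromethylsulfonyloxy)but-2-enedioate | COC(=O)/C(OS(=O)(=O)C(F)(F)F)=C/C(=O)OC(C)(C)C
F4 | step 6 | methyl 2,4,5-tris(benzyloxy)benzoate | COC(=O)c1cc(OCc2ccccc2)c(OCc2ccccc2)cc1OCc1ccccc1
F5 | step 6 | [3,4,6-tris(benzyloxy)-2-(methoxycarbonyl)phenyl]magnesium chloride | COC(=O)c1c([Mg]Cl)c(OCc2ccccc2)c(OCc2ccccc2)cc1OCc1ccccc1
F6 | step 6 | methyl ester of hydroxy acid 11 (hydroxy tetraester) | COC(=O)/C(=C/C(=O)OC(C)(C)C)[C@@H](c1c(OCc2ccccc2)c(OCc2ccccc2)cc(OCc2ccccc2)c1C(=O)OC)[C@H](O)C(=O)OC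
F7 | step 3 | racemic cis-epoxide (rac-6) | COC(=O)C1OC1/C(C(=O)OC)=C\C(=O)OC(C)(C)C
F8 | step 3 | (2R,3R)-3-[(E)-4-(tert-butoxy)-1-methoxy-1,4-dioxobut-2-en-2-yl]oxirane-2-carboxylic acid | OC(=O)[C@@H]1O[C@@H]1/C(C(=O)OC)=C\C(=O)OC(C)(C)C
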